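**Retrosynthetic overview**
- The target is reached from its 7,7''-diacetate by cutting two ester C–O bonds; the skeleton and both (S) centres are unchanged.
- Key disconnection: the C3'–C3''' biaryl bond, which joins two phenol ortho carbons that are both nucleophilic by nature. In the forward direction one molecule of (2S)-7-O-acetylnaringenin is oxidised to its ring B phenoxyl (an electrophilic, enolonium-type arenol equivalent at C3') and is attacked by C3' of a second molecule.
- (2S)-7-O-Acetylnaringenin comes from (2S)-naringenin and acetic anhydride; the acetate masks the 7-OH and lowers the reactivity of ring A.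
- Ring order: rings A, B and the pyranone ring C arrive intact from naringenin with C2 already (S). No ring is built; the only skeletal bond made is the ring B–ring B' bond.

Assumption: the target is (2S,2''S)-3',3'''-binaringenin as the SMILES shows, and (2S)-naringenin is bought in ≥98% ee.

**Step 1**
Reactants: 1 (2S)-naringenin; 2 acetic anhydride
Product: 3 (2S)-7-O-acetylnaringenin
Conditions: Ac2O (1.05 equiv), pyridine, 0 °C, 1 h
Reagents that add atoms: acetic anhydride, CC(=O)OC(C)=O
Why: Regioselective O-acylation (nucleophilic acyl substitution): the 7-OH is the most acidic phenol (para to the C4 carbonyl, pKa about 7.5 against about 10 for the 4'-OH) and reacts first, the 5-OH is held in a hydrogen bond to C4=O and does not react at 0 °C, and pyridine is too weak a base to open the pyranone, so C2 stays (S).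

**Step 2**
Reactants: 3 (2S)-7-O-acetylnaringenin (two molecules)
Product: 5 (2S,2''S)-7,7''-di-O-acetyl-3',3'''-binaringenin, via ring B phenoxyl radical 4 (not isolated)
Conditions: 9-mesityl-10-methylacridinium tetrafluoroborate (5 mol%), O2 (1 atm), HFIP (1,1,1,3,3,3-hexafluoropropan-2-ol, 0.05 M), 450 nm LEDs, 23 °C, stopped at ca. 60% conversion, 3 recovered
Reagents that add atoms: none
Why: Proposed new method: the excited acridinium oxidises the only free, non-chelated phenol of 3 (the 4'-OH, the most easily oxidised site) to the phenoxyl radical 4, whose ortho carbon C3' is now electron-poor (the polarity of this enol-type carbon is reversed); it is attacked by the nucleophilic C3' of a second, unoxidised molecule of 3, and loss of one more electron and two protons (O2 turns the catalyst over) rearomatises both rings to the 2,2'-biphenol; ring A is disfavoured as a partner because its 5-OH is chelated to C4=O, its 7-oxygen is acylated, its carbonyl is hydrogen-bonded by HFIP, and C6/C8 each sit between two oxygen substituents; the closest known reaction type is the acridinium/O2/HFIP photocatalytic oxidative homocoupling of 4-alkylphenols, which couples protected tyrosine ortho–ortho to dityrosine with its stereocentre intact; no stereocentre is made or broken (both C2 centres come from 1, and the biaryl axis with only two ortho substituents rotates freely).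

**Step 3**
Reactants: 5 (2S,2''S)-7,7''-di-O-acetyl-3',3'''-binaringenin
Product: 6 (2S,2''S)-3',3'''-binaringenin
Conditions: HCl (1.25 M in MeOH), 0 → 23 °C, 3 h
Reagents that add atoms: none
Why: Acid-catalysed transesterification (methanolysis) of the two aryl acetates; the flavanone is configurationally stable in dilute acid at room temperature (ring opening to the chalcone needs base or hot strong acid), so both (S) centres are kept.

**Compound list**
1 | (2S)-naringenin, (2S)-5,7-dihydroxy-2-(4-hydroxyphenyl)-2,3-dihydrochromen-4-one | O=C1C[C@@H](c2ccc(O)cc2)Oc2cc(O)cc(O)c21 | starting material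
2 | acetic anhydride | CC(=O)OC(C)=O | starting material
3 | (2S)-7-O-acetylnaringenin, (2S)-5-hydroxy-2-(4-hydroxyphenyl)-4-oxo-2,3-dihydrochromen-7-yl acetate | O=C1C[C@@H](c2ccc(O)cc2)Oc2cc(OC(C)=O)cc(O)c21 | intermediate
4 | ring B (4'-O) phenoxyl radical of 3 | O=C1C[C@@H](c2ccc([O])cc2)Oc2cc(OC(C)=O)cc(O)c21 | intermediate
5 | (2S,2''S)-7,7''-di-O-acetyl-3',3'''-binaringenin (two units of 3 joined C3'–C3''', each biaryl carbon ortho to a free 4'-OH) | O=C1C[C@@H](c2ccc(O)c(-c3cc([C@@H]4CC(=O)c5c(O)cc(OC(C)=O)cc5O4)ccc3O)c2)Oc2cc(OC(C)=O)cc(O)c21 | intermediate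
6 | (2S,2''S)-3',3'''-binaringenin | O=C1C[C@@H](c2ccc(O)c(-c3cc([C@@H]4CC(=O)c5c(O)cc(O)cc5O4)ccc3O)c2)Oc2cc(O)cc(O)c21 | target

**Step count and risks**
Total step count: 3. Longest linear sequence: 3.

Any (2R)-naringenin in 1 ends up almost entirely in the (2S,2''R) diastereomer of 5 (about 2% from 98% ee material), so the enantiomeric purity of the (2S,2''S) product exceeds that of 1.

Most likely to fail, in this order: step 2, step 1, step 3.

Step 2 is the riskiest. Ring A of a second molecule (C8 or C6) may compete as the nucleophile and give 3',8''- or 3',6''-linked dimers. C–O coupling may give diaryl ethers. The biphenol 5 or the benzylic C2–H may be over-oxidised (to oligomers or the flavone). A realistic yield is 30–40% with recovered 3. Fallback, setting out from 3 and coming back to the route at 5: the biaryl bond is made under steric control instead of redox control.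
- 3 is treated with pinacolborane (1.05 equiv, THF, 23 °C), which borylates the free 4'-OH and gives the O-boryl phenol F1.
- In the same flask, [Ir(OMe)(cod)]2 (1.5 mol%), 4,4'-di-tert-butyl-2,2'-bipyridine (3 mol%) and B2pin2 (1.2 equiv) at 60 °C borylate the only reachable aryl C–H, the one next to the O-boryl group, giving the C,O-diboryl compound F2. C6 and C8 each lie between two oxygen substituents, and C2'/C6' lie next to the chroman ring.
- Methanol work-up frees the phenol and gives (2S)-7-O-acetyl-3'-(4,4,5,5-tetramethyl-1,3,2-dioxaborolan-2-yl)naringenin F3.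
- F3 is homocoupled oxidatively (Pd(OAc)2 5 mol%, O2 1 atm, KHCO3, acetone/H2O, 23 °C). Divalent palladium takes up two aryl groups by transmetalation, reductive elimination forms the C3'–C3''' bond, and O2 returns zerovalent palladium to divalent palladium. The product is 5, and step 3 follows unchanged.

Step 1 can fail through poor discrimination between the 7-OH and the 4'-OH, giving the 4'-acetate and the 4',7-diacetate. Fallback, setting out from 1 and coming back at 6: no protecting group is used, and the selectivity is set by electrode potential. 1 is electrolysed at controlled potential at its first anodic wave, which belongs to the 4'-OH (graphite felt anode, about +0.85 V against Ag/AgCl, Pt cathode, divided cell, MeCN/acetate buffer pH 4.7, NaClO4, 10 °C, 1 F/mol). Only ring B is oxidised; the phenoxyl radicals couple with each other at C3', as tyrosyl radicals do on the way to dityrosine, and ring A, not oxidised at this potential, takes no part. Tautomerisation gives 6 directly in a weakly acidic medium that does not epimerise C2. No new compound arises (entry F0).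

Step 3 can fail through partial epimerisation at C2 or incomplete cleavage. Fallback, setting out from 1 and coming back at 6: the acetate is replaced by a group that leaves under neutral hydrogenolysis.
- 1 with benzyl chloroformate (1.05 equiv, pyridine, 0 °C) gives (2S)-7-O-(benzyloxycarbonyl)naringenin F4, with the same 7-selectivity as in step 1.
- The photo-oxidative coupling of step 2 gives (2S,2''S)-7,7''-bis-O-(benzyloxycarbonyl)-3',3'''-binaringenin F5.
- H2 (1 atm), Pd/C, EtOAc, 23 °C frees both phenols without acid or base and gives 6.

**Further compounds**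
F1 | step 2 | (2S)-7-O-acetyl-4'-O-(4,4,5,5-tetramethyl-1,3,2-dioxaborolan-2-yl)naringenin | O=C1C[C@@H](c2ccc(OB3OC(C)(C)C(C)(C)O3)cc2)Oc2cc(OC(C)=O)cc(O)c21
F2 | step 2 | (2S)-7-O-acetyl-4'-O,3'-bis(4,4,5,5-tetramethyl-1,3,2-dioxaborolan-2-yl)naringenin | O=C1C[C@@H](c2ccc(OB3OC(C)(C)C(C)(C)O3)c(B3OC(C)(C)C(C)(C)O3)c2)Oc2cc(OC(C)=O)cc(O)c21
F3 | step 2 | (2S)-7-O-acetyl-3'-(4,4,5,5-tetramethyl-1,3,2-dioxaborolan-2-yl)naringenin | O=C1C[C@@H](c2ccc(O)c(B3OC(C)(C)C(C)(C)O3)c2)Oc2cc(OC(C)=O)cc(O)c21
F0 | step 1 | none | none
F4 | step 3 | (2S)-7-O-(benzyloxycarbonyl)naringenin | O=C1C[C@@H](c2ccc(O)cc2)Oc2cc(OC(=O)OCc3ccccc3)cc(O)c21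
F5 | step 3 | (2S,2''S)-7,7''-bis-O-(benzyloxycarbonyl)-3',3'''-binaringenin | O=C1C[C@@H](c2ccc(O)c(-c3cc([C@@H]4CC(=O)c5c(O)cc(OC(=O)OCc6ccccc6)cc5O4)ccc3O)c2)Oc2cc(OC(=O)OCc3ccccc3)cc(O)c21
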